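## Structural features

The target is a linear tridepside: three benzene rings joined by two aryl ester bonds, with the C1 carbonyl of ring A on O4 of ring B, the C1 carbonyl of ring B on O4 of ring C, and the free carboxylic acid on C1 of ring C. Rings B and C are orsellinate units (C1 carbonyl, C2 hydroxyl, C4 oxygen, C6 methyl). Ring A is the same unit with an extra acetoxy group at C5, between the C4 hydroxyl and the C6 methyl, so its oxygens at C2, C4 and C5 form a hydroxyquinol pattern. There is no stereocentre and no ring beyond the three arenes; the problem is regiochemistry and telling seven oxygen functions apart. The fragile groups are the two aryl esters, which are active esters towards base, nucleophiles and phenoxides, and the C5 acetate, which sits next to a free phenol at C4 and can shift or be solvolysed. Every carbonyl carbon is flanked by two ortho substituents, so each esterification is hindered and needs a reactive acyl donor. The real difficulty is to have O4 of rings B and C free exactly when it is acylated, while O2 and the terminal acid carry groups that come off at the end without touching the acetate or the depside links. The key step uses the fact that in rings B and C the C6 methyl and the C1 carboxyl are on adjacent carbons and C1 is next to the C2 oxygen: these two carbons map onto the triple bond of a 3,5-dioxygenated benzyne, so methyl and carboxyl can be added across it in one operation while O2 and O4 already carry different protecting groups.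

## Logic of the disconnections

25 to 24. The five oxygen–benzyl bonds are cut: the ethers at O2 and O4 of ring A, O2 of ring B and O2 of ring C, and the ester on the ring C carboxyl. One neutral reductive operation then uncovers every acidic group while the C5 acetate and both depside links are spectators. All earlier intermediates become non-acidic and easy to purify. The forward step must go to completion at five sites without base or alcohol, so that the acetate neither shifts to O4 nor is solvolysed.

24 to 23 and 14. The ester bond between the ring A carbonyl and O4 of ring B is cut. Ring A, the only ring with the acetate, is brought in last, and the molecule splits into two pieces of similar size. The forward step must acylate one phenol with a di-ortho-substituted aroyl chloride without transferring the acetyl group; 23 is made in the flask from 22.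

14 to 13, then to 12 and 11. First the O4–Si bond on ring B is cut, then the ester bond between the ring B carbonyl and O4 of ring C. The silyl group keeps O4 of ring B inert while ring C is attached; its removal must be buffered so that the phenoxide does not attack an aryl ester. The didepside is reduced to two monocyclic units.

12 and 11 to 9. Both units come from the same acid: 12 by exchange of Cl for OH, 11 through 10 by cutting the O4–Si bond and the ester O–benzyl bond. One building block serves two rings. This requires that 9 carry a permanent group on O2 and a temporary one on O4.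

9 to 3, 4 and 5, through 8, 7 and 6. The C6–CH3 and C1–CO2H bonds are cut together. They sit on adjacent carbons with C1 next to O2, the pattern formed when a carbon nucleophile and an electrophile add across a 3-alkoxyaryne. Two carbon–carbon bonds are gained in one flask from a benzene that has only two oxygens and a fluorine. The forward step needs metalation between F and the benzyloxy group, and methyl addition at the aryne carbon remote from that group.

3 to 2 to 1. The O–Si bond and then one O–benzyl bond are cut. Since 1 is symmetric, either hydroxyl gives the same monoether, so the only requirement is to stop at monoalkylation.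

22 to 21 to 19, through 20. The carboxyl is taken back to an aldehyde and the C1–CHO bond is cut. The carbon is introduced by electrophilic substitution on an arene whose three oxygens are already differentiated. The step must attack the position between O2 and the methyl group and not the one between O2 and O4.

19 to 18 to 16, through 17, and to 15. The acetyl–O5 bond is cut, the C5–O bond is traced to a C5–CHO bond by aryl migration to oxygen, and the two benzyl ethers are removed. The formyl group of commercial 15 already marks the one ring position that must become O5. The oxidation must make the aryl group migrate in preference to hydride.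

## Other disconnections considered

Alternative 1: The cut is bond C1–C2 of ring A, which unravels the ring into a dienylketene and then into racemic cyclobutenone A2, where the acetoxy group and an (E)-crotonate arm share one quaternary carbon.
- Forward step: heating A2 should open the four-membered ring with the oxygen substituent rotating outward and the alkenyl arm inward; the ketene carbon should close onto the ester-bearing alkene carbon by 6π electrocyclization, and enolization should give benzoate A1.
- In favour: every substituent of ring A is placed by the connectivity of A2, so no electrophilic substitution has to choose between C1 and C3. On this point it is better than the chosen plan, whose step 11 depends on para-selective formylation. The acetate is present from the start, and O2 and O4 emerge differentiated.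
- Against: A2 needs regioselective addition of a metalated crotonate to an unsymmetrical four-membered dione and acetylation of a tertiary alkoxide that can fragment. An acetoxy group is a weaker donor than hydroxyl, so the outward rotation the closure relies on is less assured. A1 must still be benzylated at O2 and its tert-butyl ester cleaved before it matches 22.
- Comparison: it replaces only the five-step branch from 15 to 22, by a sequence estimated at six or seven steps. The two hindered esterifications and the endgame stay the same (equal). Mechanistically it trades a well-precedented aromatic substitution for a pericyclic cascade on a sensitive substrate. Rings B and C would still need their own source.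

Alternative 2: Two bonds are cut at once: the ester C–O bond between the ring A carbonyl and O4 of ring B, and bond C1–C6 of ring A, which opens ring A into a 6-acetoxy-3,5,7-trioxooctanoyl chain.
- Forward step: heating dioxinone A5 with benzyl lecanorate A4 should release an acylketene by cycloreversion. The 4-hydroxyl of ring B, the only phenol of A4 not hydrogen-bonded to a carbonyl, should add to it to give aryl ester A6. Aldol condensation between C2 and the C7 ketone of the chain, dehydration and enolization should give A3, and hydrogenolysis of one benzyl ester would finish the synthesis.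
- In favour: ring A and the A–B ester are made in one operation, the substitution pattern of ring A is inherent in the chain, no phenol protecting group is needed, and the endgame removes one benzyl group instead of five. In step count and in the mildness of the last step it is better than the chosen plan.
- Against: A6 is an activated aryl ester of a 3,5-dioxo acid, an arrangement expected to lactonize with expulsion of the aryloxide, so A4 could be lost instead of retained. The acetoxy group sits between two ketones, where enolization, acetyl shift and elimination are likely under aldol conditions. A5 requires acylation of a dioxinone enolate with an α-acetoxy acyl donor, a delicate multistep preparation.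
- Comparison: a ketene trapping and a polar aldol against an aryne carbometalation. Structurally it still needs A4, a didepside for which acid 9 would be as good a source as any. The chosen plan is longer, but each bond formation uses a stable, isolable partner, whereas here the decisive cyclization must outrun an easier lactonization.

Alternative 3: Three bonds of ring B are cut (C2–C3, C4–C5 and C1–C2), so that ring B is built on a ring C ester from diazo ketone A8 and siloxyalkyne A9.
- Forward step: irradiation of A8 should cause Wolff rearrangement to a vinylketene, which should add to A9 in a (2+2) sense with the unsubstituted alkyne carbon on the ketene carbonyl. 4π opening of the cyclobutenone, 6π closure and enolization should give didepside A7, with O4 of ring B silylated and O2 free.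
- In favour: the B–C ester bond is made early as an unhindered acrylate-type ester of 11, not by acylation with a di-ortho-substituted aroyl chloride; this is better than step 6 of the chosen plan. The regiochemistry follows from the polarity of ketene and ynol ether, and O4 of ring B emerges silylated as in 13, which is equal to the chosen key step in oxygen differentiation.
- Against: A8 is a light- and base-sensitive Michael acceptor that needs several steps (acylation of 11, diazo transfer). A9 is moisture-sensitive and not a standard catalogue reagent. Ketene dimerization and photoisomerization compete. A7 has a free O2–H on ring B that must be benzylated or tolerated in the acylation with 23.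
- Comparison: the annulation makes one orsellinate ring per operation and needs 11 from elsewhere, whereas the aryne step gives one acid that serves as both rings B and C. The number of steps from commercial material to 14 is estimated to be about equal. The chosen plan avoids diazo compounds and photochemistry and relies on a three-component coupling with close precedent on 3,5-dialkoxyfluorobenzenes.

Key step: step 3

Remark on the chemistry: each ring is numbered with C1 as the carbon bearing its carbonyl group. Re-deriving the key step atom by atom shows that 3, 6, 7, 8 and 9 are consistent: the C–F carbon of 3 becomes the methyl-bearing C6 of 9 and the lithiated carbon becomes C1. n-BuLi is chosen as base because the doubly activated ring position does not need sec-BuLi, which would raise the risk of benzylic metalation.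

## Route

Step 1
Reactants: 1 5-fluororesorcinol (5-fluorobenzene-1,3-diol)
Product: 2 3-(benzyloxy)-5-fluorophenol
Conditions: BnBr (1.0 equiv), K2CO3 (1.1 equiv), DMF, 0 °C → rt; recovered 1 recycled
Reagents that add atoms: benzyl bromide, BrCc1ccccc1
Why: Williamson ether synthesis; both hydroxyls of 1 are equivalent, so the only selectivity issue is mono- against bis-alkylation, which is handled by limiting the halide and separating and recycling the diol.

Step 2
Reactants: 2 3-(benzyloxy)-5-fluorophenol
Product: 3 1-(benzyloxy)-3-fluoro-5-(triisopropylsilyloxy)benzene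
Conditions: TIPSCl, imidazole, DMF, rt
Reagents that add atoms: chlorotriisopropylsilane, CC(C)[Si](Cl)(C(C)C)C(C)C
Why: Imidazole-promoted O-silylation of a phenol; the bulky silyl ether survives organolithium and Grignard reagents, shields the ring position beside it from metalation and is later removed by fluoride without touching the benzyl ether.

Step 3
Reactants: 3 1-(benzyloxy)-3-fluoro-5-(triisopropylsilyloxy)benzene; 4 methylmagnesium bromide; 5 carbon dioxide
Product: 9 2-(benzyloxy)-6-methyl-4-(triisopropylsilyloxy)benzoic acid, via 2-lithio fluoroarene 6 (not isolated), via benzyne 7 (not isolated), via arylmagnesium bromide 8 (not isolated)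
Conditions: n-BuLi (1.05 equiv), THF, −78 °C; MeMgBr (3 equiv), −78 °C → rt; CO2 (g), −20 °C → rt; aq. HCl to pH 3
Reagents that add atoms: none
Why: n-BuLi removes the ring proton between fluorine and the benzyloxy group, the only position acidified by both substituents and able to hold lithium on the ether oxygen, giving 6; the position between fluorine and the bulky, weakly coordinating silyloxy group is metalated far more slowly, and the weaker base n-BuLi leaves the benzylic CH2 alone. On warming in the presence of excess 4, 6 loses LiF and gives aryne 7. The benzyloxy group beside the triple bond withdraws electrons inductively and distorts the aryne, so the remote carbon (the former C–F carbon) is the electrophilic one; the methyl group of 4 adds there and magnesium ends on the carbon ortho to oxygen, where the carbanion is stabilized inductively and by O→Mg coordination (8). The silyloxy group, further from the triple bond, should have only a minor influence. 8 is then carboxylated by 5 at the carbon flanked by methyl and benzyloxy, and acidification gives 9 with O2 benzylated and O4 silylated. The closest known reaction type is the three-component coupling of ortho-lithiated fluoroarenes (3-alkoxyarynes) with Grignard reagents and an electrophile such as CO2. No ring is closed and no stereocentre is formed. The step needs site selectivity in the lithiation, regioselectivity in the carbomagnesiation and capture of 7 by 4 instead of by 6; these are secured by the F/OBn flanking, by the inductive effect of the benzyloxy group and by the excess of 4.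

Step 4
Reactants: 9 2-(benzyloxy)-6-methyl-4-(triisopropylsilyloxy)benzoic acid
Product: 10 benzyl 2-(benzyloxy)-6-methyl-4-(triisopropylsilyloxy)benzoate
Conditions: BnBr, KHCO3, DMF, rt
Reagents that add atoms: benzyl bromide, BrCc1ccccc1
Why: SN2 O-alkylation of the carboxylate, which is not slowed by the two ortho substituents because the new bond forms at the benzylic carbon; hydrogencarbonate is too weak a base to cleave the aryl silyl ether.

Step 5
Reactants: 10 benzyl 2-(benzyloxy)-6-methyl-4-(triisopropylsilyloxy)benzoate
Product: 11 benzyl 2-(benzyloxy)-4-hydroxy-6-methylbenzoate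
Conditions: TBAF, AcOH, THF, 0 °C
Reagents that add atoms: none
Why: Fluoride-induced desilylation driven by the Si–F bond; acetic acid buffers the phenoxide so that the benzyl ester is not attacked, and only O4 is set free.

Step 6
Reactants: 9 2-(benzyloxy)-6-methyl-4-(triisopropylsilyloxy)benzoic acid; 11 benzyl 2-(benzyloxy)-4-hydroxy-6-methylbenzoate
Product: 13 benzyl 2-(benzyloxy)-4-{[2-(benzyloxy)-6-methyl-4-(triisopropylsilyloxy)benzoyl]oxy}-6-methylbenzoate, via acid chloride 12 (not isolated)
Conditions: 9, (COCl)2, DMF (cat.), CH2Cl2, 0 °C → rt, evaporate; then 11, Et3N, DMAP (cat.), CH2Cl2, 0 °C → rt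
Reagents that add atoms: none
Why: Acid chloride formation under DMF catalysis followed by DMAP-catalysed O-acylation of a phenol; the di-ortho-substituted acid needs this level of activation, and O4 is the only nucleophilic site of 11 because O2 and the carboxyl are benzylated.

Step 7
Reactants: 13 benzyl 2-(benzyloxy)-4-{[2-(benzyloxy)-6-methyl-4-(triisopropylsilyloxy)benzoyl]oxy}-6-methylbenzoate
Product: 14 benzyl 2-(benzyloxy)-4-{[2-(benzyloxy)-4-hydroxy-6-methylbenzoyl]oxy}-6-methylbenzoate
Conditions: TBAF, AcOH, THF, 0 °C
Reagents that add atoms: none
Why: Buffered fluoride desilylation as in step 5; the acetic acid keeps the liberated phenoxide protonated so that it does not transesterify the aryl ester link between rings B and C.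

Step 8
Reactants: 15 2,4-dihydroxy-6-methylbenzaldehyde
Product: 16 2,4-bis(benzyloxy)-6-methylbenzaldehyde
Conditions: BnBr (2.5 equiv), K2CO3, DMF, 60 °C
Reagents that add atoms: benzyl bromide, BrCc1ccccc1
Why: Double Williamson etherification; warming is needed for the hydrogen-bonded 2-hydroxyl, and the aldehyde is inert to carbonate.

Step 9
Reactants: 16 2,4-bis(benzyloxy)-6-methylbenzaldehyde
Product: 18 2,4-bis(benzyloxy)-6-methylphenol, via aryl formate 17 (not isolated)
Conditions: mCPBA, CH2Cl2, 0 °C → rt; then K2CO3 (cat.), MeOH, 0 °C, under argon
Reagents that add atoms: 3-chloroperoxybenzoic acid, OOC(=O)c1cccc(Cl)c1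
Why: Baeyer–Villiger (Dakin-type) oxidation; in the peracid adduct the electron-rich aryl group migrates in preference to hydride, and mild methanolysis of formate 17 frees the phenol, turning the formyl-bearing ring position into the future O5 of ring A.

Step 10
Reactants: 18 2,4-bis(benzyloxy)-6-methylphenol
Product: 19 2,4-bis(benzyloxy)-6-methylphenyl acetate
Conditions: Ac2O, pyridine, DMAP (cat.), CH2Cl2, 0 °C → rt
Reagents that add atoms: acetic anhydride, CC(=O)OC(C)=O
Why: O-acetylation of a phenol; it caps the air-sensitive phenol at once and distinguishes O5 from the benzylated O2 and O4 for the rest of the route.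

Step 11
Reactants: 19 2,4-bis(benzyloxy)-6-methylphenyl acetate
Product: 21 5-acetoxy-2,4-bis(benzyloxy)-6-methylbenzaldehyde, via iminium chloride 20 (not isolated)
Conditions: POCl3, DMF, 0 → 60 °C; then aq. NaOAc, rt
Reagents that add atoms: N,N-dimethylformamide, CN(C)C=O; water, O
Why: Vilsmeier–Haack formylation; the open position between the C2 benzyloxy group and the methyl group is para to the C4 benzyloxy group, and the bulky chloroiminium ion is expected to prefer it over the position squeezed between two benzyloxy groups, in line with the formylation of 3,5-dialkoxytoluenes ortho to methyl. Buffered hydrolysis of 20 keeps the acetate.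

Step 12
Reactants: 21 5-acetoxy-2,4-bis(benzyloxy)-6-methylbenzaldehyde
Product: 22 5-acetoxy-2,4-bis(benzyloxy)-6-methylbenzoic acid
Conditions: NaClO2, NaH2PO4, 2-methyl-2-butene, t-BuOH/THF/H2O, 0 °C → rt
Reagents that add atoms: sodium chlorite, [Na+].[O-]Cl=O
Why: Pinnick oxidation of an aldehyde to the acid at mildly acidic pH, which leaves the acetate and benzyl ethers intact; the alkene scavenges hypochlorous acid so that the electron-rich ring is not chlorinated.

Step 13
Reactants: 22 5-acetoxy-2,4-bis(benzyloxy)-6-methylbenzoic acid; 14 benzyl 2-(benzyloxy)-4-{[2-(benzyloxy)-4-hydroxy-6-methylbenzoyl]oxy}-6-methylbenzoate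
Product: 24 benzyl 4-{[4-({5-acetoxy-2,4-bis(benzyloxy)-6-methylbenzoyl}oxy)-2-(benzyloxy)-6-methylbenzoyl]oxy}-2-(benzyloxy)-6-methylbenzoate, via acid chloride 23 (not isolated)
Conditions: 22, (COCl)2, DMF (cat.), CH2Cl2, 0 °C → rt, evaporate; then 14, Et3N, DMAP (cat.), CH2Cl2, 0 °C → rt
Reagents that add atoms: none
Why: Acid chloride formation and DMAP-catalysed O-acylation as in step 6; the aroyl chloride is far more electrophilic than the hindered aryl acetate, so aroylation of the single free phenol of 14 should outrun acetyl transfer.

Step 14
Reactants: 24 benzyl 4-{[4-({5-acetoxy-2,4-bis(benzyloxy)-6-methylbenzoyl}oxy)-2-(benzyloxy)-6-methylbenzoyl]oxy}-2-(benzyloxy)-6-methylbenzoate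
Product: 25 4-{[4-({5-acetoxy-2,4-dihydroxy-6-methylbenzoyl}oxy)-2-hydroxy-6-methylbenzoyl]oxy}-2-hydroxy-6-methylbenzoic acid (CNP0154030.0)
Conditions: H2 (1 atm), 10% Pd on carbon (Pd/C), EtOAc/THF, rt
Reagents that add atoms: none
Why: Hydrogenolysis of four benzyl ethers and one benzyl ester; aryl acetates and aryl esters are inert to H2 on Pd/C, and the neutral, alcohol-free medium avoids acetyl shift from O5 to O4 and transesterification.

## Compound list

1 | 5-fluororesorcinol (5-fluorobenzene-1,3-diol) | Oc1cc(O)cc(F)c1 | starting material
2 | 3-(benzyloxy)-5-fluorophenol | Oc1cc(F)cc(OCc2ccccc2)c1 | intermediate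
3 | 1-(benzyloxy)-3-fluoro-5-(triisopropylsilyloxy)benzene | Fc1cc(OCc2ccccc2)cc(O[Si](C(C)C)(C(C)C)C(C)C)c1 | intermediate
4 | methylmagnesium bromide | C[Mg]Br | starting material
5 | carbon dioxide | O=C=O | starting material
6 | [2-(benzyloxy)-6-fluoro-4-(triisopropylsilyloxy)phenyl]lithium | [Li]c1c(F)cc(O[Si](C(C)C)(C(C)C)C(C)C)cc1OCc1ccccc1 | intermediate (not isolated)
7 | 3-(benzyloxy)-5-(triisopropylsilyloxy)benzyne (1,2-didehydrobenzene) | C1#CC(OCc2ccccc2)=CC(O[Si](C(C)C)(C(C)C)C(C)C)=C1 | intermediate (not isolated)
8 | [2-(benzyloxy)-6-methyl-4-(triisopropylsilyloxy)phenyl]magnesium bromide | Cc1cc(O[Si](C(C)C)(C(C)C)C(C)C)cc(OCc2ccccc2)c1[Mg]Br | intermediate (not isolated)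
9 | 2-(benzyloxy)-6-methyl-4-(triisopropylsilyloxy)benzoic acid | Cc1cc(O[Si](C(C)C)(C(C)C)C(C)C)cc(OCc2ccccc2)c1C(=O)O | intermediate
10 | benzyl 2-(benzyloxy)-6-methyl-4-(triisopropylsilyloxy)benzoate | Cc1cc(O[Si](C(C)C)(C(C)C)C(C)C)cc(OCc2ccccc2)c1C(=O)OCc1ccccc1 | intermediate
11 | benzyl 2-(benzyloxy)-4-hydroxy-6-methylbenzoate | Cc1cc(O)cc(OCc2ccccc2)c1C(=O)OCc1ccccc1 | intermediate
12 | 2-(benzyloxy)-6-methyl-4-(triisopropylsilyloxy)benzoyl chloride | Cc1cc(O[Si](C(C)C)(C(C)C)C(C)C)cc(OCc2ccccc2)c1C(Cl)=O | intermediate (not isolated)
13 | benzyl 2-(benzyloxy)-4-{[2-(benzyloxy)-6-methyl-4-(triisopropylsilyloxy)benzoyl]oxy}-6-methylbenzoate | Cc1cc(O[Si](C(C)C)(C(C)C)C(C)C)cc(OCc2ccccc2)c1C(=O)Oc1cc(C)c(C(=O)OCc2ccccc2)c(OCc2ccccc2)c1 | intermediate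
14 | benzyl 2-(benzyloxy)-4-{[2-(benzyloxy)-4-hydroxy-6-methylbenzoyl]oxy}-6-methylbenzoate | Cc1cc(O)cc(OCc2ccccc2)c1C(=O)Oc1cc(C)c(C(=O)OCc2ccccc2)c(OCc2ccccc2)c1 | intermediate
15 | 2,4-dihydroxy-6-methylbenzaldehyde | Cc1cc(O)cc(O)c1C=O | starting material
16 | 2,4-bis(benzyloxy)-6-methylbenzaldehyde | Cc1cc(OCc2ccccc2)cc(OCc2ccccc2)c1C=O | intermediate
17 | 2,4-bis(benzyloxy)-6-methylphenyl formate | Cc1cc(OCc2ccccc2)cc(OCc2ccccc2)c1OC=O | intermediate (not isolated)
18 | 2,4-bis(benzyloxy)-6-methylphenol | Cc1cc(OCc2ccccc2)cc(OCc2ccccc2)c1O | intermediate
19 | 2,4-bis(benzyloxy)-6-methylphenyl acetate | CC(=O)Oc1c(OCc2ccccc2)cc(OCc2ccccc2)cc1C | intermediate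
20 | N-{[3-acetoxy-4,6-bis(benzyloxy)-2-methylphenyl]methylidene}-N-methylmethanaminium chloride | CC(=O)Oc1c(OCc2ccccc2)cc(OCc2ccccc2)c(C=[N+](C)C)c1C.[Cl-] | intermediate (not isolated)
21 | 5-acetoxy-2,4-bis(benzyloxy)-6-methylbenzaldehyde | CC(=O)Oc1c(OCc2ccccc2)cc(OCc2ccccc2)c(C=O)c1C | intermediate
22 | 5-acetoxy-2,4-bis(benzyloxy)-6-methylbenzoic acid | CC(=O)Oc1c(OCc2ccccc2)cc(OCc2ccccc2)c(C(=O)O)c1C | intermediate
23 | 5-acetoxy-2,4-bis(benzyloxy)-6-methylbenzoyl chloride | CC(=O)Oc1c(OCc2ccccc2)cc(OCc2ccccc2)c(C(Cl)=O)c1C | intermediate (not isolated)
24 | benzyl 4-{[4-({5-acetoxy-2,4-bis(benzyloxy)-6-methylbenzoyl}oxy)-2-(benzyloxy)-6-methylbenzoyl]oxy}-2-(benzyloxy)-6-methylbenzoate | CC(=O)Oc1c(OCc2ccccc2)cc(OCc2ccccc2)c(C(=O)Oc2cc(C)c(C(=O)Oc3cc(C)c(C(=O)OCc4ccccc4)c(OCc4ccccc4)c3)c(OCc3ccccc3)c2)c1C | intermediate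
25 | 4-{[4-({5-acetoxy-2,4-dihydroxy-6-methylbenzoyl}oxy)-2-hydroxy-6-methylbenzoyl]oxy}-2-hydroxy-6-methylbenzoic acid (CNP0154030.0) | CC(=O)Oc1c(O)cc(O)c(C(=O)Oc2cc(C)c(C(=O)Oc3cc(C)c(C(=O)O)c(O)c3)c(O)c2)c1C | target

## Step count and least certain steps

Total: 14 steps. Longest linear sequence: 9 steps (steps 1, 2, 3, 4, 5, 6, 7, 13, 14); the ring A branch (steps 8 to 12) joins at step 13.

Step 3 (key step). What may go wrong:
- metalation at the benzylic CH2 followed by 1,2-migration of the benzyl group;
- metalation beside the silyloxy group, which would carry the protecting groups into exchanged positions;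
- capture of the aryne by the aryllithium or by butyl species instead of by methyl, because a methyl Grignard reagent is a slow nucleophile;
- protonation of the arylmagnesium before carboxylation.

Fallback without an aryne, by known chemistry, setting out from 15 and returning at 9: selective silylation of the non-chelated 4-hydroxyl of 15 (TIPSCl, imidazole, CH2Cl2) should give 2-hydroxy-6-methyl-4-(triisopropylsilyloxy)benzaldehyde F1. Mitsunobu benzylation of the chelated 2-hydroxyl (benzyl alcohol, PPh3, DIAD, THF) should give 2-(benzyloxy)-6-methyl-4-(triisopropylsilyloxy)benzaldehyde F2. Pinnick oxidation (NaClO2, NaH2PO4, 2-methyl-2-butene) then leads to 9.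

Step 11. What may go wrong:
- slow or misdirected electrophilic attack, because the chloroiminium ion is bulky, the wanted position lies between a benzyloxy and a buttressed methyl group, the acetate deactivates the ring, and the position between the two benzyloxy groups competes;
- partial loss of the acetate during the hydrolysis.

Fallback that forms the C1–carbon bond by halogen–metal exchange and brings in the acetate afterwards, setting out from 18 and returning at 22:
- silylation (TBSCl, imidazole, DMF) to tert-butyl[2,4-bis(benzyloxy)-6-methylphenoxy]dimethylsilane F3;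
- bromination with the small, para-selective electrophile NBS (MeCN, 0 °C) to [4,6-bis(benzyloxy)-3-bromo-2-methylphenoxy](tert-butyl)dimethylsilane F4;
- bromine–lithium exchange (n-BuLi, THF, −78 °C) and carboxylation with CO2 to 2,4-bis(benzyloxy)-5-(tert-butyldimethylsilyloxy)-6-methylbenzoic acid F5;
- desilylation (TBAF, THF) to 2,4-bis(benzyloxy)-5-hydroxy-6-methylbenzoic acid F6;
- acetylation (Ac2O, pyridine, then aqueous work-up to hydrolyse the mixed anhydride) to 22.

Step 13. What may go wrong:
- acetyl transfer from the aryl acetate of 23 to the phenoxide of 14 or to DMAP;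
- slow acylation by the di-ortho-substituted chloride, which gives time for scrambling of the existing depside link.

Fallback that introduces the acetate only after the ester bond is made, setting out from 14 and from 18 (through F5, prepared as in the fallback for step 11) and returning at 24:
- F5 is converted with (COCl)2 and catalytic DMF to 2,4-bis(benzyloxy)-5-(tert-butyldimethylsilyloxy)-6-methylbenzoyl chloride F7;
- F7 acylates 14 (Et3N, DMAP, CH2Cl2) to the silyl-protected tridepside benzyl 4-{[4-({2,4-bis(benzyloxy)-5-(tert-butyldimethylsilyloxy)-6-methylbenzoyl}oxy)-2-(benzyloxy)-6-methylbenzoyl]oxy}-2-(benzyloxy)-6-methylbenzoate F8;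
- buffered desilylation (TBAF, AcOH, THF, 0 °C) gives the 5-hydroxy tridepside benzyl 4-{[4-({2,4-bis(benzyloxy)-5-hydroxy-6-methylbenzoyl}oxy)-2-(benzyloxy)-6-methylbenzoyl]oxy}-2-(benzyloxy)-6-methylbenzoate F9;
- acetylation (Ac2O, pyridine) gives 24.

Step 14. What may go wrong:
- incomplete cleavage of the hindered ortho benzyl ethers, leaving partly protected material;
- acetyl shift from O5 to the neighbouring O4, or solvolysis of the acetate, once the phenols are free.

Fallback by Lewis-acid debenzylation, setting out from 24 and returning at 25: BCl3 with pentamethylbenzene as cation scavenger in CH2Cl2 at −78 °C should cleave the four aryl benzyl ethers and the benzyl ester without a reducing agent and without affecting the acetate or the aryl esters. This fallback makes no new compound (F0).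

## Further compounds

F1 | step 3 | 2-hydroxy-6-methyl-4-(triisopropylsilyloxy)benzaldehyde | Cc1cc(O[Si](C(C)C)(C(C)C)C(C)C)cc(O)c1C=O
F2 | step 3 | 2-(benzyloxy)-6-methyl-4-(triisopropylsilyloxy)benzaldehyde | Cc1cc(O[Si](C(C)C)(C(C)C)C(C)C)cc(OCc2ccccc2)c1C=O
F3 | step 11 | tert-butyl[2,4-bis(benzyloxy)-6-methylphenoxy]dimethylsilane | Cc1cc(OCc2ccccc2)cc(OCc2ccccc2)c1O[Si](C)(C)C(C)(C)C
F4 | step 11 | [4,6-bis(benzyloxy)-3-bromo-2-methylphenoxy](tert-butyl)dimethylsilane | Cc1c(Br)c(OCc2ccccc2)cc(OCc2ccccc2)c1O[Si](C)(C)C(C)(C)C
F5 | step 11 | 2,4-bis(benzyloxy)-5-(tert-butyldimethylsilyloxy)-6-methylbenzoic acid | Cc1c(C(=O)O)c(OCc2ccccc2)cc(OCc2ccccc2)c1O[Si](C)(C)C(C)(C)C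
F6 | step 11 | 2,4-bis(benzyloxy)-5-hydroxy-6-methylbenzoic acid | Cc1c(C(=O)O)c(OCc2ccccc2)cc(OCc2ccccc2)c1O
F7 | step 13 | 2,4-bis(benzyloxy)-5-(tert-butyldimethylsilyloxy)-6-methylbenzoyl chloride | Cc1c(C(Cl)=O)c(OCc2ccccc2)cc(OCc2ccccc2)c1O[Si](C)(C)C(C)(C)C
F8 | step 13 | benzyl 4-{[4-({2,4-bis(benzyloxy)-5-(tert-butyldimethylsilyloxy)-6-methylbenzoyl}oxy)-2-(benzyloxy)-6-methylbenzoyl]oxy}-2-(benzyloxy)-6-methylbenzoate | CC(C)(C)[Si](C)(C)Oc1c(OCc2ccccc2)cc(OCc2ccccc2)c(C(=O)Oc2cc(C)c(C(=O)Oc3cc(C)c(C(=O)OCc4ccccc4)c(OCc4ccccc4)c3)c(OCc3ccccc3)c2)c1C
F9 | step 13 | benzyl 4-{[4-({2,4-bis(benzyloxy)-5-hydroxy-6-methylbenzoyl}oxy)-2-(benzyloxy)-6-methylbenzoyl]oxy}-2-(benzyloxy)-6-methylbenzoate | Oc1c(OCc2ccccc2)cc(OCc2ccccc2)c(C(=O)Oc2cc(C)c(C(=O)Oc3cc(C)c(C(=O)OCc4ccccc4)c(OCc4ccccc4)c3)c(OCc3ccccc3)c2)c1C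
F0 | step 14 | none | none
A1 | alternative 1 | tert-butyl 5-acetoxy-4-(benzyloxy)-2-hydroxy-6-methylbenzoate | CC(=O)Oc1c(OCc2ccccc2)cc(O)c(C(=O)OC(C)(C)C)c1C
A2 | alternative 1 | tert-butyl (2E)-3-[1-acetoxy-2-(benzyloxy)-4-oxocyclobut-2-en-1-yl]but-2-enoate (racemic) | CC(=O)OC1(/C(C)=C/C(=O)OC(C)(C)C)C(OCc2ccccc2)=CC1=O
A3 | alternative 2 | benzyl 4-{[4-({5-acetoxy-2,4-dihydroxy-6-methylbenzoyl}oxy)-2-hydroxy-6-methylbenzoyl]oxy}-2-hydroxy-6-methylbenzoate | CC(=O)Oc1c(O)cc(O)c(C(=O)Oc2cc(C)c(C(=O)Oc3cc(C)c(C(=O)OCc4ccccc4)c(O)c3)c(O)c2)c1C
A4 | alternative 2 | benzyl lecanorate (benzyl 4-[(2,4-dihydroxy-6-methylbenzoyl)oxy]-2-hydroxy-6-methylbenzoate) | Cc1cc(O)cc(O)c1C(=O)Oc1cc(C)c(C(=O)OCc2ccccc2)c(O)c1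
A5 | alternative 2 | 1-(2,2-dimethyl-4-oxo-4H-1,3-dioxin-6-yl)-2,4-dioxopentan-3-yl acetate (racemic) | CC(=O)C(OC(C)=O)C(=O)CC1=CC(=O)OC(C)(C)O1
A6 | alternative 2 | benzyl 4-({4-[(6-acetoxy-3,5,7-trioxooctanoyl)oxy]-2-hydroxy-6-methylbenzoyl}oxy)-2-hydroxy-6-methylbenzoate (racemic) | CC(=O)C(OC(C)=O)C(=O)CC(=O)CC(=O)Oc1cc(C)c(C(=O)Oc2cc(C)c(C(=O)OCc3ccccc3)c(O)c2)c(O)c1
A7 | alternative 3 | benzyl 2-(benzyloxy)-4-{[2-hydroxy-6-methyl-4-(triisopropylsilyloxy)benzoyl]oxy}-6-methylbenzoate | Cc1cc(O[Si](C(C)C)(C(C)C)C(C)C)cc(O)c1C(=O)Oc1cc(C)c(C(=O)OCc2ccccc2)c(OCc2ccccc2)c1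
A8 | alternative 3 | benzyl 2-(benzyloxy)-4-{[(2E)-5-diazo-3-methyl-4-oxopent-2-enoyl]oxy}-6-methylbenzoate | [N-]=[N+]=CC(=O)/C(C)=C/C(=O)Oc1cc(C)c(C(=O)OCc2ccccc2)c(OCc2ccccc2)c1
A9 | alternative 3 | (triisopropylsilyloxy)acetylene (ethynyloxy-triisopropylsilane) | C#CO[Si](C(C)C)(C(C)C)C(C)C
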